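**Remark.** Icetexane (9(10→20)-abeo-abietane) numbering is used throughout: ring A = C1–C5, C10; ring B = C5, C6, C7, C8, C9, C20, C10; ring C = C8, C9, C11–C14; C18 = methyl on C4; C19 = lactone carbonyl. "7a" is read as 7α, which the SMILES shows as (7R); the target is (4S,5S,7R,10S).

## Retrosynthetic overview

1. Target 24 ⇐ C12–O demethylation, oxidation of ring C to the quinone, and acetylation/reduction at C7, from keto lactone 20 (ring C carried as its 11,12,14-trimethoxy arene).
2. 20 ⇐ butenolide 17 in one flask: Michael addition closes ring B (C5–C6), then lactone-enolate alkylation closes ring A (C3–C4). Ring order: arene, lactone (as butenolide), ring B, ring A.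
3. Enabling feature: the γ-lactone ring (C19, O, C10, C5, C4) in its butenolide form. C5 is a Michael acceptor, C4 is a latent enolate α to C19, and quaternary C10 carries both tethers on opposite faces (C20–aryl–acetyl and the C1–C2–C3–I chain).
4. 17 ⇐ diol 11 (oxidation, Z-olefination/lactonization, Stille acetylation, Cl→I) ⇐ Sharpless epoxidation of allylic alcohol 9 and benzylic epoxide reduction, which set C10.
5. 9 ⇐ Horner–Wadsworth–Emmons union of aldehyde 5 (from 1,2,4-trimethoxybenzene) with phosphonate 7.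

Key step: step 14

## Route

Step 1
Reactants: 1 1,2,4-trimethoxybenzene
Product: 2 2-(2,3,6-trimethoxyphenyl)propan-2-ol
Conditions: n-BuLi, THF, 0 °C; acetone, −78 → 23 °C; then H2O
Reagents that add atoms: acetone, CC(C)=O
Why: Directed ortho-lithiation occurs at the ring carbon flanked by two methoxy groups, and the aryllithium adds to acetone (1,2-addition).

Step 2
Reactants: 2 2-(2,3,6-trimethoxyphenyl)propan-2-ol
Product: 3 1,2,4-trimethoxy-3-(propan-2-yl)benzene
Conditions: Et3SiH, CF3CO2H, CH2Cl2, 0 → 23 °C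
Reagents that add atoms: none
Why: Ionic hydrogenation: the tertiary benzylic cation, stabilized by two ortho methoxy groups, is reduced by hydride transfer from the silane.

Step 3
Reactants: 3 1,2,4-trimethoxy-3-(propan-2-yl)benzene
Product: 4 1-bromo-2,4,5-trimethoxy-3-(propan-2-yl)benzene
Conditions: NBS, MeCN, 0 → 23 °C
Reagents that add atoms: N-bromosuccinimide, BrN1C(=O)CCC1=O
Why: Electrophilic aromatic bromination should go to the free position that is ortho to one methoxy group and para to another (future C8), not to the position activated by a single methoxy group.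

Step 4
Reactants: 4 1-bromo-2,4,5-trimethoxy-3-(propan-2-yl)benzene
Product: 5 2-bromo-3,5,6-trimethoxy-4-(propan-2-yl)benzaldehyde
Conditions: LiN(i-Pr)2, THF, −78 °C; DMF, −78 → 0 °C; then H2O
Reagents that add atoms: N,N-dimethylformamide, CN(C)C=O
Why: Deprotonative ortho-metalation removes the only ring hydrogen (acidified by the flanking bromine and methoxy group), and formylation with DMF at −78 °C should outrun loss of LiBr.

Step 5
Reactants: 6 triethyl phosphonoacetate
Product: 7 ethyl 5-chloro-2-(diethoxyphosphoryl)pentanoate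
Conditions: NaH, DMF, 0 °C; 1-bromo-3-chloropropane, 0 → 23 °C
Reagents that add atoms: 1-bromo-3-chloropropane, ClCCCBr
Why: SN2 alkylation of the phosphonoacetate anion occurs at the bromide end of the dihalide, bromide being the far better leaving group.

Step 6
Reactants: 5 2-bromo-3,5,6-trimethoxy-4-(propan-2-yl)benzaldehyde; 7 ethyl 5-chloro-2-(diethoxyphosphoryl)pentanoate
Product: 8 ethyl (2E)-3-[2-bromo-3,5,6-trimethoxy-4-(propan-2-yl)phenyl]-2-(3-chloropropyl)prop-2-enoate
Conditions: NaH, THF, 0 → 40 °C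
Reagents that add atoms: none
Why: Horner–Wadsworth–Emmons olefination of an aryl aldehyde with an α-alkyl phosphonoacetate should give mainly the (E)-enoate (aryl trans to the ester); a minor (Z)-isomer would be removed here.

Step 7
Reactants: 8 ethyl (2E)-3-[2-bromo-3,5,6-trimethoxy-4-(propan-2-yl)phenyl]-2-(3-chloropropyl)prop-2-enoate
Product: 9 (2E)-3-[2-bromo-3,5,6-trimethoxy-4-(propan-2-yl)phenyl]-2-(3-chloropropyl)prop-2-en-1-ol
Conditions: i-Bu2AlH, CH2Cl2, −78 °C; then H2O
Reagents that add atoms: none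
Why: 1,2-Reduction of the enoate by the aluminium hydride gives the allylic alcohol; the aryl bromide and alkyl chloride are inert.

Step 8
Reactants: 9 (2E)-3-[2-bromo-3,5,6-trimethoxy-4-(propan-2-yl)phenyl]-2-(3-chloropropyl)prop-2-en-1-ol
Product: 10 [(2R,3R)-3-[2-bromo-3,5,6-trimethoxy-4-(propan-2-yl)phenyl]-2-(3-chloropropyl)oxiran-2-yl]methanol
Conditions: t-BuOOH, Ti(Oi-Pr)4 (10 mol %), D-(−)-diethyl tartrate (12 mol %), 4 Å MS, CH2Cl2, −20 °C
Reagents that add atoms: tert-butyl hydroperoxide, CC(C)(C)OO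
Why: Sharpless asymmetric epoxidation of the trisubstituted (E)-allylic alcohol; the D-(−)-tartrate catalyst should deliver oxygen to the face that gives the (2R,3R)-epoxide, which fixes the future C10–O bond, the only stereocenter carried into the key step.

Step 9
Reactants: 10 [(2R,3R)-3-[2-bromo-3,5,6-trimethoxy-4-(propan-2-yl)phenyl]-2-(3-chloropropyl)oxiran-2-yl]methanol
Product: 11 (2S)-2-{[2-bromo-3,5,6-trimethoxy-4-(propan-2-yl)phenyl]methyl}-5-chloropentane-1,2-diol
Conditions: i-Bu2AlH, CH2Cl2, −20 → 0 °C; then H2O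
Reagents that add atoms: none
Why: Reductive opening of a 2,3-epoxy alcohol by i-Bu2AlH at C3 (the 1,2-diol-forming mode) is favored further here because C3 is benzylic and C2 is fully substituted; the C10–O bond is untouched.

Step 10
Reactants: 11 (2S)-2-{[2-bromo-3,5,6-trimethoxy-4-(propan-2-yl)phenyl]methyl}-5-chloropentane-1,2-diol
Product: 12 (2S)-2-{[2-bromo-3,5,6-trimethoxy-4-(propan-2-yl)phenyl]methyl}-5-chloro-2-hydroxypentanal
Conditions: TEMPO (10 mol %), PhI(OAc)2, CH2Cl2, 23 °C
Reagents that add atoms: none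
Why: Oxoammonium (TEMPO) oxidation is selective for the primary alcohol and cannot oxidize the tertiary one.

Step 11
Reactants: 12 (2S)-2-{[2-bromo-3,5,6-trimethoxy-4-(propan-2-yl)phenyl]methyl}-5-chloro-2-hydroxypentanal
Product: 14 (5S)-5-{[2-bromo-3,5,6-trimethoxy-4-(propan-2-yl)phenyl]methyl}-5-(3-chloropropyl)-3-methylfuran-2(5H)-one, via Z-hydroxy ester 13 (not isolated)
Conditions: ethyl 2-[bis(2,2,2-trifluoroethoxy)phosphoryl]propanoate, KN(SiMe3)2, 18-crown-6, THF, −78 °C; then TsOH (cat.), CH2Cl2, 23 °C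
Reagents that add atoms: ethyl 2-[bis(2,2,2-trifluoroethoxy)phosphoryl]propanoate, CCOC(=O)C(C)P(=O)(OCC(F)(F)F)OCC(F)(F)F
Why: Still–Gennari olefination should give the (Z)-enoate, whose ester is cis to the tertiary hydroxyl, and acid-catalyzed lactonization then closes the α-methyl butenolide without touching C10.

Step 12
Reactants: 14 (5S)-5-{[2-bromo-3,5,6-trimethoxy-4-(propan-2-yl)phenyl]methyl}-5-(3-chloropropyl)-3-methylfuran-2(5H)-one
Product: 16 (5S)-5-{[2-acetyl-3,5,6-trimethoxy-4-(propan-2-yl)phenyl]methyl}-5-(3-chloropropyl)-3-methylfuran-2(5H)-one, via enol ether 15 (not isolated)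
Conditions: tributyl(1-ethoxyvinyl)stannane, Pd(P(t-Bu)3)2 (5 mol %), CsF, dioxane, 100 °C; then 1 M HCl, THF, 23 °C
Reagents that add atoms: tributyl(1-ethoxyvinyl)stannane, CCCC[Sn](CCCC)(CCCC)C(=C)OCC; water, O
Why: Stille coupling of the hindered, electron-rich aryl bromide under bulky-phosphine palladium catalysis with fluoride activation, then hydrolysis of the enol ether, installs the aryl methyl ketone (C7, C6); the alkyl chloride and butenolide should not react.

Step 13
Reactants: 16 (5S)-5-{[2-acetyl-3,5,6-trimethoxy-4-(propan-2-yl)phenyl]methyl}-5-(3-chloropropyl)-3-methylfuran-2(5H)-one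
Product: 17 (5S)-5-{[2-acetyl-3,5,6-trimethoxy-4-(propan-2-yl)phenyl]methyl}-5-(3-iodopropyl)-3-methylfuran-2(5H)-one
Conditions: NaI, acetone, 56 °C
Reagents that add atoms: sodium iodide, [Na+].[I-]
Why: Finkelstein halide exchange (SN2) is driven by precipitation of NaCl and gives the more reactive electrophile for the ring closure.

Step 14
Reactants: 17 (5S)-5-{[2-acetyl-3,5,6-trimethoxy-4-(propan-2-yl)phenyl]methyl}-5-(3-iodopropyl)-3-methylfuran-2(5H)-one
Product: 20 (4S,5S,10S)-11,12,14-trimethoxy-7-oxoicetexa-8,11,13-trien-19,10-olide, via ketone lithium enolate 18 (not isolated), via Michael-adduct lactone enolate 19 (not isolated)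
Conditions: LiN(i-Pr)2 (2.3 equiv), THF, −78 → −30 °C; DMPU, −30 → 0 °C; then H2O
Reagents that add atoms: none
Why: The base first makes the kinetic enolate of the aryl methyl ketone (18; the butenolide has no γ-hydrogen), whose C6 adds to C5 of the butenolide (Michael addition) and so unmasks C4 as a lactone enolate (19); the second equivalent of base takes up the now acidic C6–H so that proton transfer cannot quench the C4 enolate, which then displaces iodide at C3 (intramolecular enolate alkylation). The closest known reaction type is the tandem conjugate addition–enolate alkylation of butenolides (Michael-initiated ring closure), here with both partners tethered to C10. Ring B closes 7-exo-trig and ring A closes 6-exo-tet with the enolate double bond endocyclic to the lactone, giving the 6-oxabicyclo[3.2.1]octan-7-one. C5 is set by the C20 tether, because the ketone enolate can reach C5 only on the butenolide face that carries the arylmethyl group, so ring B is cis-fused to the lactone; C4 is set by the C1–C3 tether, because the bridged lactone can form only on the face that carries the iodopropyl chain, which leaves the methyl group on the opposite face. The step needs alkylation at C4 and not at C6: the lactone enolate is the more basic and more nucleophilic of the two, its carbon sits 1,3-cis to the chain, and attack from C6 would have to build a strained benzo-fused bicyclo[4.3.1] system across trans-disposed substituents on C5 and C10.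

Step 15
Reactants: 20 (4S,5S,10S)-11,12,14-trimethoxy-7-oxoicetexa-8,11,13-trien-19,10-olide
Product: 21 (4S,5S,7R,10S)-7-hydroxy-11,12,14-trimethoxyicetexa-8,11,13-trien-19,10-olide (7α-alcohol)
Conditions: (S)-2-methyl-CBS-oxazaborolidine (20 mol %), BH3·SMe2, THF, −20 °C; then H2O
Reagents that add atoms: none
Why: Corey–Bakshi–Shibata reduction under reagent control: with aryl carbon C8 as the large and C6H2 as the small substituent, the (S)-catalyst should deliver hydride to the face that gives the (7R)-carbinol (7α-OH), while the hindered lactone is not reduced by borane at this temperature.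

Step 16
Reactants: 21 (4S,5S,7R,10S)-7-hydroxy-11,12,14-trimethoxyicetexa-8,11,13-trien-19,10-olide
Product: 22 (4S,5S,7R,10S)-7-acetoxy-11,12,14-trimethoxyicetexa-8,11,13-trien-19,10-olide
Conditions: Ac2O, DMAP (cat.), pyridine, CH2Cl2, 23 °C
Reagents that add atoms: acetic anhydride, CC(=O)OC(C)=O
Why: DMAP-catalyzed O-acylation of the secondary benzylic alcohol proceeds with retention at C7.

Step 17
Reactants: 22 (4S,5S,7R,10S)-7-acetoxy-11,12,14-trimethoxyicetexa-8,11,13-trien-19,10-olide
Product: 23 (4S,5S,7R,10S)-7-acetoxy-12-methoxy-11,14-dioxoicetexa-8,12-dien-19,10-olide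
Conditions: (NH4)2Ce(NO3)6, MeCN–H2O, 0 °C
Reagents that add atoms: water, O
Why: Oxidative demethylation of the para-dimethoxy pair (C11, C14) by ceric ammonium nitrate gives the p-quinone and leaves the C12 methyl ether as a vinylogous ester; acetate and lactone are stable to the mildly acidic oxidant.

Step 18
Reactants: 23 (4S,5S,7R,10S)-7-acetoxy-12-methoxy-11,14-dioxoicetexa-8,12-dien-19,10-olide
Product: 24 7α-acetoxy-6,7-dihydroicetexone, (4S,5S,7R,10S)-7-acetoxy-12-hydroxy-11,14-dioxoicetexa-8,12-dien-19,10-olide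
Conditions: BCl3, CH2Cl2, −78 °C; then H2O
Reagents that add atoms: none
Why: Lewis acid ether cleavage: BCl3 chelated between the C11 carbonyl and the C12 methoxy oxygen should cleave this activated methyl ether at −78 °C by chloride attack on the methyl group, conditions under which the acetate on the electron-poor quinone ring and the lactone should survive.

## Compound list

1 | 1,2,4-trimethoxybenzene | COc1ccc(OC)c(OC)c1 | starting material
2 | 2-(2,3,6-trimethoxyphenyl)propan-2-ol | COc1ccc(OC)c(C(C)(C)O)c1OC | intermediate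
3 | 1,2,4-trimethoxy-3-(propan-2-yl)benzene | COc1ccc(OC)c(C(C)C)c1OC | intermediate
4 | 1-bromo-2,4,5-trimethoxy-3-(propan-2-yl)benzene | COc1cc(Br)c(OC)c(C(C)C)c1OC | intermediate
5 | 2-bromo-3,5,6-trimethoxy-4-(propan-2-yl)benzaldehyde | COc1c(C=O)c(Br)c(OC)c(C(C)C)c1OC | intermediate
6 | triethyl phosphonoacetate | CCOC(=O)CP(=O)(OCC)OCC | starting material
7 | ethyl 5-chloro-2-(diethoxyphosphoryl)pentanoate | CCOC(=O)C(CCCCl)P(=O)(OCC)OCC | intermediate
8 | ethyl (2E)-3-[2-bromo-3,5,6-trimethoxy-4-(propan-2-yl)phenyl]-2-(3-chloropropyl)prop-2-enoate | CCOC(=O)/C(CCCCl)=C/c1c(Br)c(OC)c(C(C)C)c(OC)c1OC | intermediate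
9 | (2E)-3-[2-bromo-3,5,6-trimethoxy-4-(propan-2-yl)phenyl]-2-(3-chloropropyl)prop-2-en-1-ol | OC/C(CCCCl)=C/c1c(Br)c(OC)c(C(C)C)c(OC)c1OC | intermediate
10 | [(2R,3R)-3-[2-bromo-3,5,6-trimethoxy-4-(propan-2-yl)phenyl]-2-(3-chloropropyl)oxiran-2-yl]methanol | OC[C@@]1(CCCCl)O[C@@H]1c2c(Br)c(OC)c(C(C)C)c(OC)c2OC | intermediate
11 | (2S)-2-{[2-bromo-3,5,6-trimethoxy-4-(propan-2-yl)phenyl]methyl}-5-chloropentane-1,2-diol | OC[C@@](CCCCl)(O)Cc1c(Br)c(OC)c(C(C)C)c(OC)c1OC | intermediate
12 | (2S)-2-{[2-bromo-3,5,6-trimethoxy-4-(propan-2-yl)phenyl]methyl}-5-chloro-2-hydroxypentanal | O=C[C@@](CCCCl)(O)Cc1c(Br)c(OC)c(C(C)C)c(OC)c1OC | intermediate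
13 | ethyl (2Z,4S)-4-{[2-bromo-3,5,6-trimethoxy-4-(propan-2-yl)phenyl]methyl}-7-chloro-4-hydroxy-2-methylhept-2-enoate (not isolated) | CCOC(=O)/C(C)=C\[C@@](CCCCl)(O)Cc1c(Br)c(OC)c(C(C)C)c(OC)c1OC | intermediate
14 | (5S)-5-{[2-bromo-3,5,6-trimethoxy-4-(propan-2-yl)phenyl]methyl}-5-(3-chloropropyl)-3-methylfuran-2(5H)-one | CC1=C[C@](CCCCl)(Cc2c(Br)c(OC)c(C(C)C)c(OC)c2OC)OC1=O | intermediate
15 | (5S)-5-(3-chloropropyl)-5-{[2-(1-ethoxyethenyl)-3,5,6-trimethoxy-4-(propan-2-yl)phenyl]methyl}-3-methylfuran-2(5H)-one (not isolated) | CC1=C[C@](CCCCl)(Cc2c(C(=C)OCC)c(OC)c(C(C)C)c(OC)c2OC)OC1=O | intermediate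
16 | (5S)-5-{[2-acetyl-3,5,6-trimethoxy-4-(propan-2-yl)phenyl]methyl}-5-(3-chloropropyl)-3-methylfuran-2(5H)-one | CC1=C[C@](CCCCl)(Cc2c(C(C)=O)c(OC)c(C(C)C)c(OC)c2OC)OC1=O | intermediate
17 | (5S)-5-{[2-acetyl-3,5,6-trimethoxy-4-(propan-2-yl)phenyl]methyl}-5-(3-iodopropyl)-3-methylfuran-2(5H)-one | CC1=C[C@](CCCI)(Cc2c(C(C)=O)c(OC)c(C(C)C)c(OC)c2OC)OC1=O | intermediate
18 | lithium enolate of the acetyl group of 17 (not isolated) | CC1=C[C@](CCCI)(Cc2c(C(=C)[O-])c(OC)c(C(C)C)c(OC)c2OC)OC1=O.[Li+] | intermediate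
19 | lithium C4 enolate of (5S,10S)-3-iodo-11,12,14-trimethoxy-7-oxo-3,4-seco-icetexa-8,11,13-trien-19,10-olide, shown as the monolithium species (not isolated) | O=C1C[C@H]2C(C)=C([O-])O[C@@]2(CCCI)Cc2c1c(OC)c(C(C)C)c(OC)c2OC.[Li+] | intermediate
20 | (4S,5S,10S)-11,12,14-trimethoxy-7-oxoicetexa-8,11,13-trien-19,10-olide | O=C1C[C@@H]2[C@]3(CCC[C@]2(C)C(=O)O3)Cc2c1c(OC)c(C(C)C)c(OC)c2OC | intermediate
21 | (4S,5S,7R,10S)-7-hydroxy-11,12,14-trimethoxyicetexa-8,11,13-trien-19,10-olide | O[C@@H]1C[C@@H]2[C@]3(CCC[C@]2(C)C(=O)O3)Cc2c1c(OC)c(C(C)C)c(OC)c2OC | intermediate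
22 | (4S,5S,7R,10S)-7-acetoxy-11,12,14-trimethoxyicetexa-8,11,13-trien-19,10-olide | CC(=O)O[C@@H]1C[C@@H]2[C@]3(CCC[C@]2(C)C(=O)O3)Cc2c1c(OC)c(C(C)C)c(OC)c2OC | intermediate
23 | (4S,5S,7R,10S)-7-acetoxy-12-methoxy-11,14-dioxoicetexa-8,12-dien-19,10-olide | CC(=O)O[C@@H]1C[C@@H]2[C@]3(CCC[C@]2(C)C(=O)O3)CC2=C1C(=O)C(C(C)C)=C(OC)C2=O | intermediate
24 | 7α-acetoxy-6,7-dihydroicetexone | CC(=O)O[C@@H]1C[C@@H]2[C@]3(CCC[C@]2(C)C(=O)O3)CC2=C1C(=O)C(C(C)C)=C(O)C2=O | target

## Step count and risks

Total step count: 18. Longest linear sequence: 17 steps (steps 1–4 and 6–18 from 1,2,4-trimethoxybenzene); step 5 is a one-step branch.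

Steps most likely to fail:

1. **Step 14.** The seven-membered Michael closure may be slow, proton transfer from C6–H may stall the cascade at the Michael adduct, or alkylation may occur at C6 instead of C4. Fallback, from 16 to 21, separating the two ring closures: catalytic KOt-Bu in THF at 0 °C should effect only the reversible intramolecular Michael addition of 16 and give the tricyclic Michael adduct F1 (C4–H, either epimer). Reduction as in step 15 gives the 7α-alcohol F2. Silylation (t-BuMe2SiOTf, 2,6-lutidine) gives the silyl ether F3, in which C4 is the only enolizable carbon. NaI in acetone gives the iodide F4. LiN(i-Pr)2 in THF–DMPU then closes ring A by lactone enolate alkylation to the tetracyclic silyl ether F5, and Bu4NF in THF returns the route at 21.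

2. **Step 15.** Poor facial selectivity if the substrate bias of the cis-lactone-fused benzosuberone overrides the catalyst. Fallback, from 20 to 22, by inversion: substrate-controlled reduction (NaBH4, CeCl3, MeOH, −40 °C) would give the 7β-alcohol F6, and Mitsunobu reaction with acetic acid (PPh3, diisopropyl azodicarboxylate, THF, 0 °C) would give the 7α-acetate with inversion, returning at 22.

3. **Step 18.** Ionization or cleavage of the benzylic acetate, or chloride addition to the quinone, may compete with ether cleavage. Fallback, from 21 to 24, with acetylation postponed: oxidation of 21 as in step 17 gives the 7α-hydroxy methoxyquinone F7. BCl3 at −78 °C gives the 7α-hydroxy hydroxyquinone F8, with no acetate present to be lost. Ac2O/pyridine gives the 7α,12-diacetate F9. The vinylogous anhydride at O12 is then removed selectively (NH4OAc, MeOH–H2O, 23 °C), which leaves the secondary acetate and gives 24.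

## Further compounds

F1 | step 14 | (5S,10S)-3-chloro-11,12,14-trimethoxy-7-oxo-3,4-seco-icetexa-8,11,13-trien-19,10-olide (C4 epimers) | O=C1C[C@H]2C(C)C(=O)O[C@@]2(CCCCl)Cc2c1c(OC)c(C(C)C)c(OC)c2OC
F2 | step 14 | (5S,7R,10S)-3-chloro-7-hydroxy-11,12,14-trimethoxy-3,4-seco-icetexa-8,11,13-trien-19,10-olide | O[C@@H]1C[C@H]2C(C)C(=O)O[C@@]2(CCCCl)Cc2c1c(OC)c(C(C)C)c(OC)c2OC
F3 | step 14 | (5S,7R,10S)-7-(tert-butyldimethylsilyloxy)-3-chloro-11,12,14-trimethoxy-3,4-seco-icetexa-8,11,13-trien-19,10-olide | CC(C)(C)[Si](C)(C)O[C@@H]1C[C@H]2C(C)C(=O)O[C@@]2(CCCCl)Cc2c1c(OC)c(C(C)C)c(OC)c2OC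
F4 | step 14 | (5S,7R,10S)-7-(tert-butyldimethylsilyloxy)-3-iodo-11,12,14-trimethoxy-3,4-seco-icetexa-8,11,13-trien-19,10-olide | CC(C)(C)[Si](C)(C)O[C@@H]1C[C@H]2C(C)C(=O)O[C@@]2(CCCI)Cc2c1c(OC)c(C(C)C)c(OC)c2OC
F5 | step 14 | (4S,5S,7R,10S)-7-(tert-butyldimethylsilyloxy)-11,12,14-trimethoxyicetexa-8,11,13-trien-19,10-olide | CC(C)(C)[Si](C)(C)O[C@@H]1C[C@@H]2[C@]3(CCC[C@]2(C)C(=O)O3)Cc2c1c(OC)c(C(C)C)c(OC)c2OC
F6 | step 15 | (4S,5S,7S,10S)-7-hydroxy-11,12,14-trimethoxyicetexa-8,11,13-trien-19,10-olide (7β-alcohol) | O[C@H]1C[C@@H]2[C@]3(CCC[C@]2(C)C(=O)O3)Cc2c1c(OC)c(C(C)C)c(OC)c2OC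
F7 | step 18 | (4S,5S,7R,10S)-7-hydroxy-12-methoxy-11,14-dioxoicetexa-8,12-dien-19,10-olide | O[C@@H]1C[C@@H]2[C@]3(CCC[C@]2(C)C(=O)O3)CC2=C1C(=O)C(C(C)C)=C(OC)C2=O
F8 | step 18 | (4S,5S,7R,10S)-7,12-dihydroxy-11,14-dioxoicetexa-8,12-dien-19,10-olide | O[C@@H]1C[C@@H]2[C@]3(CCC[C@]2(C)C(=O)O3)CC2=C1C(=O)C(C(C)C)=C(O)C2=O
F9 | step 18 | (4S,5S,7R,10S)-7,12-diacetoxy-11,14-dioxoicetexa-8,12-dien-19,10-olide | CC(=O)O[C@@H]1C[C@@H]2[C@]3(CCC[C@]2(C)C(=O)O3)CC2=C1C(=O)C(C(C)C)=C(OC(C)=O)C2=O
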